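The numbers were set for the occasion; the result is computed.

The pitfall in this flask is to set the coupling constant 46 /M/h against the self-condensation constant 0.54 /M/h, see the first far larger, and expect the partner to go to target.

solid substrate 1.5 M; partner 1.50 M; time 6.0 h

    solid substrate ⇌ dissolved substrate, rate k1*(cs1 - [dissolved substrate]) while solid is left; crystals form when [dissolved substrate] > cs1 (cs1 = 0.36 M, k1 = 3.7 /h)
    dissolved substrate + partner → target (k2 = 46 /M/h)
    solid product ⇌ target, rate k3*(cs3 - [target]) while solid is left; crystals form when [target] > cs3 (cs3 = 0.74 M, k3 = 22 /h)
    target ⇌ isomer of the product (K4 = 0.76, k4 = 0.13 /h)
    2 partner → self-condensation product (k5 = 0.54 /M/h)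

- for target the solid product is counted in
- two of one species on the left: rate k times its square, two consumed each time
- as a solid, counted per litre of solution: solid substrate, solid product
- at the start none of the solid substrate is in solution
- run time (flask): 6.0 h

- target and solid product together at 6.0 h, in percent of the solid substrate charged
- the change that raises the amount of target and solid product together at 6.0 h, in percent of the solid substrate charged most ("none" if none brings more than 2 percentage points) (winter / summer / spring / midnight / none)
- amount of target and solid product together at 6.0 h, in percent of the solid substrate charged, after summer

- winter: doubling the solubility in step 3, all else as stated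
- summer: doubling the amount of partner, all else as stated
- spring: doubling the solubility in step 1, all else as stated
- midnight: doubling the dissolution coefficient of step 1, all else as stated

In the first instants none of the solid substrate is in solution. Dissolved substrate lasts 0.60 min by step 2 with the partner as charged, far less than the dissolution time 16.2 min, so I take what dissolves to couple at once. Dissolution is then the rate-limiting step, and coupling runs near a ceiling that ignores c(partner), while self-condensation goes with its square. The quantity I carry is where the two draws on partner are equal, the crossover concentration, c×:

ceiling = 3.7 /h × 0.36 M = 1.33 M/h

c× = √(ceiling / (2 × 0.54 /M/h)) = 1.11 M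

share of spent partner that couples = 1 / (1 + (c(partner)/c×) squared)

The partner starts above c×. At the charge I reckon the two draws together at 3.76 M/h, so I expect it to fall through c× early, after about 0.104 h. The share is 35.4% at the charge, 68.7% at 0.750 M, and 1 as c(partner) nears zero. Simpson's rule gives a mean share of 68.4%, so 1.03 M couples, which is 68.4% of the solid substrate charged, and I reckon the partner lasts 0.770 h.

At the end, target relaxes towards isomer with a half-life of 2.30 h, towards an equilibrium isomer share of 43.2%. Dating the target from the midpoint of coupling, it keeps 64.8%, so I expect 44.3%.

The same share ranks the changes. Summer couples 1.27 M. Spring and midnight each double the ceiling and couple 1.20 M, less than summer. Winter doesn't enter the share. I choose summer and stop there, with no figure for its yield.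

The forecast says 45%, summer and 65%, on the ground that “self-condensation burns partner fast early on”. Its first figure lies just above mine, and its choice is mine.

The flask gives 43.4%. Summer gains most, 19 percentage points, reaching 62.6%.

In the neighbouring flask with 0.90 M of partner, c× stays 1.11 M and the charge starts below it. The shares 60.4% and 85.9% give a mean of 84.0%, so 0.756 M couples over 0.568 h. Target then keeps 64.5%, which makes 32.5%. That neighbouring flask gives 31.2%, beside 16.9% of isomer.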